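**Retrosynthetic overview**
- Feature: ring A (C4a, C5, C6, C7, C8, C8a; OMe on C6, OH on C7) is fused through C4a/C8a to ring B (C1 aryl, C2 and C3 CH2OAc, C4 CH2). Ring A is cut at C4a–C8a and C5–C6 into a 6-substituted 3-methoxy-4-benzyloxy-2-pyrone (pyrone C3→C6, C4→C7, C5→C8, C6→C8a) and a terminal alkyne (→C4a, C5) at the end of the C1–C4 chain.
- Rings A and B form together in one pyrone–alkyne Diels–Alder/CO2 extrusion. The menthyloxy lactone ring is made before it and opened after it.
- C2 and C3 come from conjugate addition and alkylation on (5R)-5-(l-menthyloxy)butenolide. C1 carries the most acidic hydrogen, so it is fixed last, by protonation of its dienolate, not in the conjugate addition.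
- The pyrone donor is built from benzylated homosyringic ester and the acetoacetate dianion, then methoxylated at pyrone C-3 (diazo transfer, Rh O–H insertion) and O-benzylated.
- End game: LiAlH4 (frees menthol, gives the diol), acetylation, hydrogenolysis of both benzyl ethers.

Key step: step 9

Remark: tetralin numbering of the target (C1–C4, C4a, C5–C8, C8a) is used for these carbons throughout. Homosyringic acid is taken as commercially available. The C1–H between pyrone C-6 and the aryl ring is assumed more acidic than the lactone α-H, which is why the side chain is attached through a dianion in step 8.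

**Step 1**
Reactants: 1 2-(4-hydroxy-3,5-dimethoxyphenyl)acetic acid
Product: 2 benzyl 2-[4-(benzyloxy)-3,5-dimethoxyphenyl]acetate
Conditions: BnBr (2.3 equiv), K2CO3, DMF, 60 °C
Reagents that add atoms: benzyl bromide BrCc1ccccc1
Why: Williamson O-alkylation of phenoxide and carboxylate gives the hydrogenolysable phenol protection and an ester that serves as acyl donor in step 2.

**Step 2**
Reactants: 2 benzyl 2-[4-(benzyloxy)-3,5-dimethoxyphenyl]acetate; 3 methyl acetoacetate
Product: 4 methyl 6-[4-(benzyloxy)-3,5-dimethoxyphenyl]-3,5-dioxohexanoate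
Conditions: 3 (2.5 equiv), NaH then n-BuLi, THF, 0 °C; add 2, 0 °C to rt; aq. HCl
Reagents that add atoms: none
Why: Claisen-type γ-acylation of the acetoacetate dianion by the ester, with benzyl oxide as leaving group; excess dianion compensates for the acidity of the arylacetate CH2 and of the product.

**Step 3**
Reactants: 4 methyl 6-[4-(benzyloxy)-3,5-dimethoxyphenyl]-3,5-dioxohexanoate
Product: 5 6-[4-(benzyloxy)-3,5-dimethoxybenzyl]-4-hydroxy-2H-pyran-2-one
Conditions: DBU, toluene, reflux; aq. HCl
Reagents that add atoms: none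
Why: base-mediated enol lactonisation of the 3,5-dioxo ester (triketide cyclisation) closes the 4-hydroxy-2-pyrone with loss of methanol.

**Step 4**
Reactants: 5 6-[4-(benzyloxy)-3,5-dimethoxybenzyl]-4-hydroxy-2H-pyran-2-one
Product: 6 6-[4-(benzyloxy)-3,5-dimethoxybenzyl]-3-diazo-2H-pyran-2,4(3H)-dione
Conditions: p-ABSA, Et3N, MeCN, 0 °C to rt
Reagents that add atoms: 4-acetamidobenzenesulfonyl azide CC(=O)Nc1ccc(cc1)S(=O)(=O)N=[N+]=[N-]
Why: Regitz diazo transfer to the cyclic 1,3-dicarbonyl unit occurs at pyrone C-3, the only doubly activated carbon.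

**Step 5**
Reactants: 6 6-[4-(benzyloxy)-3,5-dimethoxybenzyl]-3-diazo-2H-pyran-2,4(3H)-dione
Product: 7 6-[4-(benzyloxy)-3,5-dimethoxybenzyl]-4-hydroxy-3-methoxy-2H-pyran-2-one
Conditions: Rh2(OAc)4 (1 mol%), MeOH, 60 °C
Reagents that add atoms: methanol CO
Why: Rh(II)-carbenoid O–H insertion into methanol places the methoxy group on pyrone C-3, and the product tautomerises to the 4-hydroxy-2-pyrone.

**Step 6**
Reactants: 7 6-[4-(benzyloxy)-3,5-dimethoxybenzyl]-4-hydroxy-3-methoxy-2H-pyran-2-one
Product: 8 4-(benzyloxy)-6-[4-(benzyloxy)-3,5-dimethoxybenzyl]-3-methoxy-2H-pyran-2-one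
Conditions: BnBr, K2CO3, DMF, 40 °C
Reagents that add atoms: benzyl bromide BrCc1ccccc1
Why: O-alkylation of the vinylogous acid at O-4 with carbonate in DMF gives the 4-alkoxy-2-pyrone; the benzylic CH2 is not acidic enough to react with carbonate.

**Step 7**
Reactants: 8 4-(benzyloxy)-6-[4-(benzyloxy)-3,5-dimethoxybenzyl]-3-methoxy-2H-pyran-2-one; 9 (5R)-5-(l-menthyloxy)furan-2(5H)-one
Product: 10 (4S,5R)-4-{[4-(benzyloxy)-3,5-dimethoxyphenyl][4-(benzyloxy)-3-methoxy-2-oxo-2H-pyran-6-yl]methyl}-5-(l-menthyloxy)dihydrofuran-2(3H)-one (both epimers at the benzylic carbon C1)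
Conditions: LiHMDS (1.05 equiv), THF, −78 °C; then 9, −78 to −40 °C; AcOH
Reagents that add atoms: none
Why: Michael addition of the pyrone-stabilised benzylic anion (reacting at its exocyclic carbon) to the butenolide anti to the C-5 menthyloxy group sets tetralin C2; C1 forms without control here and is made planar again in step 8.

**Step 8**
Reactants: 10 Michael adduct (C1 epimers); 11 propargyl bromide
Product: 12 (3R,4R,5R)-4-{(S)-[4-(benzyloxy)-3,5-dimethoxyphenyl][4-(benzyloxy)-3-methoxy-2-oxo-2H-pyran-6-yl]methyl}-5-(l-menthyloxy)-3-(prop-2-yn-1-yl)dihydrofuran-2(3H)-one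
Conditions: LDA (2.2 equiv), THF/DMPU, −78 °C; 11 (1.05 equiv), −78 °C; t-BuCO2H, −78 °C; chromatography
Reagents that add atoms: none
Why: double deprotonation (C1–H first, then the lactone α-H) and SN2 alkylation of the more basic lactone enolate anti to the C-4 substituent sets tetralin C3, and kinetic protonation of the remaining planar C1 dienolate, in the conformer that minimises allylic 1,3-strain (C2–H in the dienolate plane), from the face opposite the menthyloxy-bearing acetal carbon should give (S)-C1; any C1 epimer is removed by chromatography.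

**Step 9**
Reactants: 12 propargylated pyrone lactone
Product: 14 (3R,3aR,4S,9aR)-6-(benzyloxy)-4-[4-(benzyloxy)-3,5-dimethoxyphenyl]-7-methoxy-3-(l-menthyloxy)-3a,4,9,9a-tetrahydronaphtho[2,3-c]furan-1(3H)-one, via bridged bicyclic lactone 13 (not isolated)
Conditions: 1,2-dichlorobenzene (0.01 M), BHT (cat.), 180–200 °C, sealed silanised vessel
Reagents that add atoms: none
Why: Thermal intramolecular [4+2] cycloaddition of the 2-pyrone diene (C-3 to C-6) with the tethered terminal alkyne gives the 2-oxabicyclo[2.2.2]octadienone 13, which loses CO2 by retro-[4+2]; the closest known reaction type is the intramolecular 2-pyrone–alkyne Diels–Alder/decarboxylation benzannulation. Ring B (C1, C2, C3, C4, C4a, C8a) closes as the six-membered tether ring through the new C4a–C8a bond, and ring A (C4a, C5, C6, C7, C8, C8a) is completed in the same cycloaddition through C5–C6 and becomes aromatic on CO2 loss. No stereocentre is created: the bridgehead centres of 13 disappear on aromatisation, and C1, C2, C3 and the acetal carbon are carried through unchanged. The selectivity needed is regiochemical, and the four-atom tether allows only the orientation that joins the internal alkyne carbon to pyrone C-6 and the terminal carbon to pyrone C-3, so the methoxy group ends on C6 and the benzyloxy group on C7. The trans-disubstituted lactone holds the C2 and C3 ring bonds pseudo-equatorial, which fits the half-chair of the forming ring, and the neutral base-free medium keeps the acidic C1–H from epimerising before the pyrone is consumed.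

**Step 10**
Reactants: 14 trans-lactone-fused 1-aryltetralin
Product: 15 {(1S,2R,3R)-7-(benzyloxy)-1-[4-(benzyloxy)-3,5-dimethoxyphenyl]-6-methoxy-1,2,3,4-tetrahydronaphthalene-2,3-diyl}dimethanol
Conditions: LiAlH4, THF, 0 °C to rt; Fieser work-up
Reagents that add atoms: none
Why: hydride reduction of the acylal-type lactone gives CH2OH on C3, the freed hemiacetal collapses with loss of menthoxide to an aldehyde that is reduced at once to CH2OH on C2, so no centre epimerises and the benzyl ethers are untouched.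

**Step 11**
Reactants: 15 diol
Product: 16 {(1S,2R,3R)-7-(benzyloxy)-1-[4-(benzyloxy)-3,5-dimethoxyphenyl]-6-methoxy-1,2,3,4-tetrahydronaphthalene-2,3-diyl}bis(methylene) diacetate
Conditions: Ac2O, pyridine, DMAP (cat.), CH2Cl2, 0 °C to rt
Reagents that add atoms: acetic anhydride CC(=O)OC(C)=O
Why: DMAP-catalysed acylation of the two primary alcohols, the only free hydroxyl groups present.

**Step 12**
Reactants: 16 dibenzyl diacetate
Product: 17 [(1S,2R,3R)-7-hydroxy-1-(4-hydroxy-3,5-dimethoxyphenyl)-6-methoxy-1,2,3,4-tetrahydronaphthalene-2,3-diyl]bis(methylene) diacetate (target)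
Conditions: H2 (1 atm), 10% Pd/C, EtOAc, rt
Reagents that add atoms: none
Why: hydrogenolysis of the two aryl benzyl ethers over palladium leaves the acetates, aryl methyl ethers and all three stereocentres unchanged.

**Compound list**
1 | 2-(4-hydroxy-3,5-dimethoxyphenyl)acetic acid (homosyringic acid) | COc1cc(CC(=O)O)cc(OC)c1O | starting material
2 | benzyl 2-[4-(benzyloxy)-3,5-dimethoxyphenyl]acetate | COc1cc(CC(=O)OCc2ccccc2)cc(OC)c1OCc1ccccc1 | intermediate
3 | methyl acetoacetate | CC(=O)CC(=O)OC | starting material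
4 | methyl 6-[4-(benzyloxy)-3,5-dimethoxyphenyl]-3,5-dioxohexanoate | COC(=O)CC(=O)CC(=O)Cc1cc(OC)c(OCc2ccccc2)c(OC)c1 | intermediate
5 | 6-[4-(benzyloxy)-3,5-dimethoxybenzyl]-4-hydroxy-2H-pyran-2-one | O=C1C=C(O)C=C(Cc2cc(OC)c(OCc3ccccc3)c(OC)c2)O1 | intermediate
6 | 6-[4-(benzyloxy)-3,5-dimethoxybenzyl]-3-diazo-2H-pyran-2,4(3H)-dione | [N-]=[N+]=C1C(=O)C=C(Cc2cc(OC)c(OCc3ccccc3)c(OC)c2)OC1=O | intermediate
7 | 6-[4-(benzyloxy)-3,5-dimethoxybenzyl]-4-hydroxy-3-methoxy-2H-pyran-2-one | COC1=C(O)C=C(Cc2cc(OC)c(OCc3ccccc3)c(OC)c2)OC1=O | intermediate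
8 | 4-(benzyloxy)-6-[4-(benzyloxy)-3,5-dimethoxybenzyl]-3-methoxy-2H-pyran-2-one | COC1=C(OCc2ccccc2)C=C(Cc2cc(OC)c(OCc3ccccc3)c(OC)c2)OC1=O | intermediate
9 | (5R)-5-{[(1R,2S,5R)-2-isopropyl-5-methylcyclohexyl]oxy}furan-2(5H)-one | CC(C)[C@@H]1CC[C@@H](C)C[C@H]1O[C@H]1C=CC(=O)O1 | starting material
10 | (4S,5R)-Michael adduct, pyrone/aryl-substituted methyl group on C-4 trans to the menthyloxy group, both C1 epimers | COC1=C(OCc2ccccc2)C=C(OC1=O)C(c1cc(OC)c(OCc2ccccc2)c(OC)c1)[C@H]1[C@H](O[C@@H]2C[C@H](C)CC[C@H]2C(C)C)OC(=O)C1 | intermediate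
11 | propargyl bromide (3-bromoprop-1-yne) | C#CCBr | starting material
12 | (3R,4R,5R)-lactone with (S)-configured C1, 3-propargyl trans to the C-4 substituent (cycloaddition precursor) | COC1=C(OCc2ccccc2)C=C(OC1=O)[C@H](c1cc(OC)c(OCc2ccccc2)c(OC)c1)[C@H]1[C@H](O[C@@H]2C[C@H](C)CC[C@H]2C(C)C)OC(=O)[C@@H]1CC#C | intermediate
13 | bridged 2-oxabicyclo[2.2.2]octa-5,7-dien-3-one cycloadduct (bridgehead configuration not specified; either facial adduct gives 14) | COC15C(OCc2ccccc2)=CC6(OC1=O)[C@H](c1cc(OC)c(OCc2ccccc2)c(OC)c1)[C@H]1[C@H](O[C@@H]2C[C@H](C)CC[C@H]2C(C)C)OC(=O)[C@@H]1CC6=C5 | intermediate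
14 | (3R,3aR,4S,9aR)-6-(benzyloxy)-4-[4-(benzyloxy)-3,5-dimethoxyphenyl]-7-methoxy-3-(l-menthyloxy)-3a,4,9,9a-tetrahydronaphtho[2,3-c]furan-1(3H)-one | COc1cc2c(cc1OCc1ccccc1)[C@H](c1cc(OC)c(OCc3ccccc3)c(OC)c1)[C@H]1[C@H](O[C@@H]3C[C@H](C)CC[C@H]3C(C)C)OC(=O)[C@@H]1C2 | intermediate
15 | (1S,2R,3R)-diol | COc1cc2c(cc1OCc1ccccc1)[C@H](c1cc(OC)c(OCc3ccccc3)c(OC)c1)[C@@H](CO)[C@H](CO)C2 | intermediate
16 | (1S,2R,3R)-dibenzyl diacetate | COc1cc2c(cc1OCc1ccccc1)[C@H](c1cc(OC)c(OCc3ccccc3)c(OC)c1)[C@@H](COC(C)=O)[C@H](COC(C)=O)C2 | intermediate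
17 | [(1S,2R,3R)-7-hydroxy-1-(4-hydroxy-3,5-dimethoxyphenyl)-6-methoxy-1,2,3,4-tetrahydronaphthalene-2,3-diyl]bis(methylene) diacetate | COc1cc2c(cc1O)[C@H](c1cc(OC)c(O)c(OC)c1)[C@@H](COC(C)=O)[C@H](COC(C)=O)C2 | target

**Totals**
Total steps: 12. Longest linear sequence: 12 (from 1).

**Steps most likely to fail**

1. Step 9. The electron-rich pyrone and the unactivated alkyne may cyclise only at temperatures where the acetal lactone or the terminal alkyne decomposes, or where C1 epimerises before cycloaddition. The fallback replaces the alkyne by an electron-poor alkyne equivalent. It sets out from 10: the dianion of 10 (conditions of step 8) is alkylated with 3-bromo-2-(phenylsulfonyl)prop-1-ene to give the 3-[2-(phenylsulfonyl)allyl] lactone F1. Heating F1 in toluene at 110–130 °C should give the normal-demand pyrone–vinyl sulfone cycloadduct F2, which loses CO2 to the sulfonyl cyclohexadiene F3. Elimination of benzenesulfinic acid from F3 (Et3N, same flask) aromatises ring A, and the route is rejoined at 14. Vinyl sulfones are established alkyne equivalents in intramolecular pyrone Diels–Alder arene syntheses.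

2. Step 8. The protonation of the C1 dienolate may show poor facial selectivity, since the two lactone carbons flanking C2 differ only modestly in size. The fallback uses thermodynamic equilibration and separation instead of kinetic control. It sets out from 10: alkylation as in step 8 with an unselective acetic acid quench gives 12 together with its C1 epimer F4, which is separated by chromatography. F4 is re-equilibrated at C1 with catalytic DBU in toluene at 50 °C through the pyrone dienolate and separated again, so that material returns to 12 over a few cycles.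

3. Step 7. The hindered, strongly stabilised dienolate of 8 may add incompletely or reversibly (retro-Michael on warming). The fallback uses a less stabilised carbon nucleophile and moves the benzylation behind the addition. It sets out from 7: the O,C-dianion of 7 (LDA, 2.1 equiv, THF, −78 °C) is added to 9 to give the free 4-hydroxy adduct F5. Benzylation of F5 (BnBr, K2CO3, DMF) returns to 10.

**Further compounds**
F1 | step 9 | (3R,4R,5R)-lactone as 12 with 2-(phenylsulfonyl)prop-2-en-1-yl in place of propargyl, (S)-C1 | COC1=C(OCc2ccccc2)C=C(OC1=O)[C@H](c1cc(OC)c(OCc2ccccc2)c(OC)c1)[C@H]1[C@H](O[C@@H]2C[C@H](C)CC[C@H]2C(C)C)OC(=O)[C@@H]1CC(=C)S(=O)(=O)c1ccccc1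
F2 | step 9 | 2-oxabicyclo[2.2.2]oct-5-en-3-one cycloadduct of F1 with phenylsulfonyl on C4a (new centres not specified) | COC15C(OCc2ccccc2)=CC6(OC1=O)[C@H](c1cc(OC)c(OCc2ccccc2)c(OC)c1)[C@H]1[C@H](O[C@@H]2C[C@H](C)CC[C@H]2C(C)C)OC(=O)[C@@H]1CC6(C5)S(=O)(=O)c1ccccc1
F3 | step 9 | 4a-(phenylsulfonyl)-4a,5-dihydro analogue of 14 (cyclohexa-1,3-diene after CO2 loss) | COC1=C(OCc2ccccc2)C=C2[C@H](c3cc(OC)c(OCc4ccccc4)c(OC)c3)[C@H]3[C@H](O[C@@H]4C[C@H](C)CC[C@H]4C(C)C)OC(=O)[C@@H]3CC2(C1)S(=O)(=O)c1ccccc1
F4 | step 8 | C1 epimer of 12 ((R)-configured benzylic carbon) | COC1=C(OCc2ccccc2)C=C(OC1=O)[C@@H](c1cc(OC)c(OCc2ccccc2)c(OC)c1)[C@H]1[C@H](O[C@@H]2C[C@H](C)CC[C@H]2C(C)C)OC(=O)[C@@H]1CC#C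
F5 | step 7 | 4-hydroxy analogue of 10 (free pyrone hydroxyl, both C1 epimers) | COC1=C(O)C=C(OC1=O)C(c1cc(OC)c(OCc2ccccc2)c(OC)c1)[C@H]1[C@H](O[C@@H]2C[C@H](C)CC[C@H]2C(C)C)OC(=O)C1
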